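**Retrosynthetic overview**

1. Ring numbering: O1, C2 (stereocentre carrying the C21 chain), C3H2, C4(=O), C5H=C6(Me). This dihydropyranone is the only ring and is closed last, in the key step.
2. C3–C2 and C4–C5 are made in one operation from an acyclic α-(isopropenyloxy) diazoketone. In a Wolff rearrangement C2 shifts from C4 to the diazo carbon C3 with retention, and the ketene carbon C4 is then captured by C5 of the O1-bound isopropenyl group.
3. Enabling feature: the ring is a cyclic vinylogous ester. O1 joins stereogenic C2 to the enol ether unit C6(Me)=C5, so C2–C3–C4(=O) is the one-carbon homologue of an α-alkoxy acid, and nucleophilic C5 sits where a six-membered closure onto C4 is possible.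
4. The diazoketone comes from an (R)-α-hydroxy ester by O-isopropenylation (mixed ketal, then elimination), silanolate ester cleavage, and mixed anhydride acylation of Me3SiCHN2.
5. The (R)-α-hydroxy ester comes from the chiral pool: copper-catalysed opening of methyl (R)-glycidate by the Grignard reagent of (Z)-1-bromoicos-11-ene.

Key step: step 7

Remark: the SMILES is read as the (R)-enantiomer with a (Z)-alkene, and (Z)-icos-11-en-1-ol is taken to be a purchasable material.

**Route**

Step 1
Reactants: 1 (Z)-icos-11-en-1-ol
Product: 2 (Z)-1-bromoicos-11-ene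
Conditions: CBr4, PPh3, CH2Cl2, 0 °C to rt
Reagents that add atoms: carbon tetrabromide, BrC(Br)(Br)Br
Why: Appel reaction, in which bromide displaces the alkoxyphosphonium group at a primary carbon under neutral conditions that should leave the Z-alkene untouched.

Step 2
Reactants: 2 (Z)-1-bromoicos-11-ene; 3 methyl (R)-oxirane-2-carboxylate
Product: 5 methyl (R,Z)-2-hydroxytricos-14-enoate, via (Z)-icos-11-enylmagnesium bromide 4 (not isolated)
Conditions: Mg, THF, 40 °C; then CuBr·SMe2 (10 mol %), 3 (1.2 equiv), THF, −78 to −40 °C; aq NH4Cl
Reagents that add atoms: none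
Why: Copper-catalysed Grignard opening of the terminal epoxide (SN2 at the unsubstituted carbon) should outrun addition to the ester at low temperature, and the glycidate stereocentre is not a reacting centre, so it is carried into the product as (R).

Step 3
Reactants: 5 methyl (R,Z)-2-hydroxytricos-14-enoate; 6 2-methoxypropene
Product: 7 methyl (R,Z)-2-[(2-methoxypropan-2-yl)oxy]tricos-14-enoate
Conditions: 6 (5 equiv), pyridinium p-toluenesulfonate (2 mol %), CH2Cl2, 0 °C; Et3N quench
Reagents that add atoms: none
Why: Acid-catalysed Markovnikov addition of the secondary alcohol to the enol ether (mixed ketal formation) forms no co-product and should not affect the ester, the alkene or the stereocentre.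

Step 4
Reactants: 7 methyl (R,Z)-2-[(2-methoxypropan-2-yl)oxy]tricos-14-enoate
Product: 8 methyl (R,Z)-2-(prop-1-en-2-yloxy)tricos-14-enoate
Conditions: Me3SiOTf (1.2 equiv), Et3N (1.5 equiv), CH2Cl2, 0 °C; pentane, filtration through basic alumina
Reagents that add atoms: none
Why: Silyl triflate/amine ketal-to-enol-ether elimination, in which Me3SiOTf should ionise the mixed ketal at the more basic, less hindered methoxy oxygen and Et3N removes a methyl proton from the oxocarbenium ion, leaving the stereocentre untouched.

Step 5
Reactants: 8 methyl (R,Z)-2-(prop-1-en-2-yloxy)tricos-14-enoate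
Product: 9 potassium (R,Z)-2-(prop-1-en-2-yloxy)tricos-14-enoate
Conditions: KOSiMe3 (1.05 equiv), THF, rt; concentrate and dry
Reagents that add atoms: potassium trimethylsilanolate, C[Si](C)(C)[O-].[K+]
Why: Anhydrous silanolate cleavage of the methyl ester gives the carboxylate salt without ever forming the free acid, which would add to its own isopropenyl ether, and the weakly basic conditions should not epimerise the α-alkoxy centre.

Step 6
Reactants: 9 potassium (R,Z)-2-(prop-1-en-2-yloxy)tricos-14-enoate; 10 (trimethylsilyl)diazomethane
Product: 12 (R,Z)-1-diazo-3-(prop-1-en-2-yloxy)tetracos-15-en-2-one, via isobutyl carbonic mixed anhydride 11 (not isolated)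
Conditions: iBuOCOCl (1.05 equiv), THF, −20 °C; then 10 (2 equiv, hexanes), MeCN, 0 °C to rt; cold aq NaHCO3; Et3N-deactivated silica, dark
Reagents that add atoms: none
Why: First stage of an Arndt–Eistert homologation, in which the mixed carbonic anhydride C-acylates the diazo carbon and the silyl group leaves with the carbonate, under acid-free conditions that should spare the enol ether and the α-stereocentre.

Step 7
Reactants: 12 (R,Z)-1-diazo-3-(prop-1-en-2-yloxy)tetracos-15-en-2-one
Product: 15 (R)-2-[(Z)-henicos-12-en-1-yl]-6-methyl-2,3-dihydro-4H-pyran-4-one, via alkoxyketene 13 (not isolated), via oxocarbenium enolate zwitterion 14 (not isolated)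
Conditions: hν (365 nm LEDs), dry degassed PhMe (0.005 M), 20 °C; then 60 °C; silica gel
Reagents that add atoms: none
Why: Proposed new method: direct photolysis should expel N2 from the s-Z diazoketone with concerted 1,2-shift of C2 from C4 to the diazo carbon C3 (Wolff rearrangement, forming C3–C2) to give β-alkoxy ketene 13, whose electrophilic carbon C4 is attacked in the ketene plane by C5, the terminal carbon of the tethered 2-alkoxypropene (forming C4–C5), to give zwitterion 14, which collapses by a net proton shift to C3 to the conjugated vinylogous ester (the thermodynamic tautomer, equilibration being completed on silica gel). The closest known reaction types are the Arndt–Eistert homologation of α-alkoxy acids, the first C–C bond-forming stage of stepwise ketene–enol ether [2+2] cycloadditions, and the C-acylation of enol ethers by acyl halides to β-alkoxy enones; the untested part is the intramolecular six-membered capture of a Wolff ketene by an enol ether carbon. The single ring closes in a 6-endo-trig mode with respect to the isopropenyl C=C (C5 and C6 both end up in the ring), and the competing collapse of 14 between C3 and C6 is disfavoured because it would give a strained 2-oxabicyclo[2.2.0]hexanone. No new stereocentre is made: C2 is carried over from 12 with retention, since the migrating carbon keeps its bonding pair on one face, and it is not enolisable in the product. The step needs the Wolff shift to outrun carbene chemistry (cyclopropanation of the enol ether, oxonium ylide formation) and the cyclisation to outrun ketene dimerisation; metal-free photolysis of the s-Z conformer, high dilution and the matched polarity of the partners (nucleophilic =CH2 of a 2-alkoxypropene, electrophilic ketene carbon) should secure this, and the isolated Z-alkene does not absorb at 365 nm.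

**Compound list**

1 | (Z)-icos-11-en-1-ol | CCCCCCCC/C=C\CCCCCCCCCCO | starting material
2 | (Z)-1-bromoicos-11-ene | CCCCCCCC/C=C\CCCCCCCCCCBr | intermediate
3 | methyl (R)-oxirane-2-carboxylate | COC(=O)[C@H]1CO1 | starting material
4 | (Z)-icos-11-enylmagnesium bromide | CCCCCCCC/C=C\CCCCCCCCCC[Mg]Br | intermediate
5 | methyl (R,Z)-2-hydroxytricos-14-enoate | CCCCCCCC/C=C\CCCCCCCCCCC[C@@H](O)C(=O)OC | intermediate
6 | 2-methoxypropene | COC(C)=C | starting material
7 | methyl (R,Z)-2-[(2-methoxypropan-2-yl)oxy]tricos-14-enoate | CCCCCCCC/C=C\CCCCCCCCCCC[C@@H](OC(C)(C)OC)C(=O)OC | intermediate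
8 | methyl (R,Z)-2-(prop-1-en-2-yloxy)tricos-14-enoate | CCCCCCCC/C=C\CCCCCCCCCCC[C@@H](OC(C)=C)C(=O)OC | intermediate
9 | potassium (R,Z)-2-(prop-1-en-2-yloxy)tricos-14-enoate | CCCCCCCC/C=C\CCCCCCCCCCC[C@@H](OC(C)=C)C(=O)[O-].[K+] | intermediate
10 | (trimethylsilyl)diazomethane | C[Si](C)(C)C=[N+]=[N-] | starting material
11 | (R,Z)-2-(prop-1-en-2-yloxy)tricos-14-enoic isobutyl carbonic anhydride | CCCCCCCC/C=C\CCCCCCCCCCC[C@@H](OC(C)=C)C(=O)OC(=O)OCC(C)C | intermediate
12 | (R,Z)-1-diazo-3-(prop-1-en-2-yloxy)tetracos-15-en-2-one | CCCCCCCC/C=C\CCCCCCCCCCC[C@@H](OC(C)=C)C(=O)C=[N+]=[N-] | intermediate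
13 | (3R,15Z)-3-(prop-1-en-2-yloxy)tetracosa-1,15-dien-1-one (alkoxyketene) | CCCCCCCC/C=C\CCCCCCCCCCC[C@@H](OC(C)=C)C=C=O | intermediate
14 | (R)-2-[(Z)-henicos-12-en-1-yl]-6-methyl-2,5-dihydropyran-1-ium-4-olate (oxocarbenium enolate zwitterion) | CCCCCCCC/C=C\CCCCCCCCCCC[C@@H]1C=C([O-])CC(C)=[O+]1 | intermediate
15 | (R)-2-[(Z)-henicos-12-en-1-yl]-6-methyl-2,3-dihydro-4H-pyran-4-one | CCCCCCCC/C=C\CCCCCCCCCCC[C@@H]1CC(=O)C=C(C)O1 | target

**Step count and risks**

Total steps: 7. Longest linear sequence: 7 steps (from 1).

Steps most likely to fail: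

1. Step 7. The ketene may be consumed by dimerisation or by carbene-derived pathways before C5 reaches C4. The fallback sets out from 12 and comes back at 15. Compound 12 would be photolysed (365 nm, THF) in the presence of N,O-dimethylhydroxylamine, so that ketene 13 is intercepted intermolecularly as (R,Z)-N-methoxy-N-methyl-3-(prop-1-en-2-yloxy)tetracos-15-enamide F1. MeC≡CMgBr in THF at 0 °C should then give (R,Z)-6-(prop-1-en-2-yloxy)heptacos-18-en-2-yn-4-one F2. Pyridinium p-toluenesulfonate in wet THF should hydrolyse the isopropenyl ether to (R,Z)-6-hydroxyheptacos-18-en-2-yn-4-one F3. AuCl3 (5 mol %) in CH2Cl2 should finally close the ring by 6-endo-dig oxa-cyclisation to 15. Here C3–C2 still comes from the Wolff shift, C4–C5 from acylation of the alkynyl Grignard reagent, and O1–C6 from the hydroalkoxylation.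

2. Step 6. The activated carboxyl group may attack its own enol ether, the isopropenyl group may be lost to adventitious acid, or acylation of the silyl diazomethane may be incomplete. The fallback sets out from 8 and comes back at 12, avoiding any carboxyl activation. MeNH(OMe)·HCl with iPrMgCl (THF, −20 °C) should convert 8 into (R,Z)-N-methoxy-N-methyl-2-(prop-1-en-2-yloxy)tricos-14-enamide F4. MeMgBr should give the methyl ketone (R,Z)-3-(prop-1-en-2-yloxy)tetracos-15-en-2-one F5. Kinetic enolisation at the methyl group with LiN(SiMe3)2 (THF, −78 °C) and trifluoroacetylation with CF3CO2CH2CF3 should give (R,Z)-1,1,1-trifluoro-5-(prop-1-en-2-yloxy)hexacos-17-ene-2,4-dione F6. Detrifluoroacetylative diazo transfer with MsN3, Et3N and H2O in MeCN should then give 12.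

3. Step 4. The ketal may ionise on the wrong oxygen (loss of the substrate alcohol instead of methanol), a silyl ketene acetal may form and epimerise the α-centre, or the product may hydrolyse during isolation. The fallback sets out from 5 and comes back at 8, replacing steps 3 and 4. It is an iridium-catalysed alkenyl transfer from isopropenyl acetate ([Ir(cod)Cl]2 1 mol %, Na2CO3, isopropenyl acetate, PhMe, 100 °C), in which alkoxy-iridation of the enol acetate and β-acetate elimination should give 8 directly. This fallback makes no new compound (F0).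

Further compounds
F1 | step 7 | (R,Z)-N-methoxy-N-methyl-3-(prop-1-en-2-yloxy)tetracos-15-enamide | CCCCCCCC/C=C\CCCCCCCCCCC[C@@H](OC(C)=C)CC(=O)N(C)OC
F2 | step 7 | (R,Z)-6-(prop-1-en-2-yloxy)heptacos-18-en-2-yn-4-one | CCCCCCCC/C=C\CCCCCCCCCCC[C@@H](OC(C)=C)CC(=O)C#CC
F3 | step 7 | (R,Z)-6-hydroxyheptacos-18-en-2-yn-4-one | CCCCCCCC/C=C\CCCCCCCCCCC[C@@H](O)CC(=O)C#CC
F4 | step 6 | (R,Z)-N-methoxy-N-methyl-2-(prop-1-en-2-yloxy)tricos-14-enamide | CCCCCCCC/C=C\CCCCCCCCCCC[C@@H](OC(C)=C)C(=O)N(C)OC
F5 | step 6 | (R,Z)-3-(prop-1-en-2-yloxy)tetracos-15-en-2-one | CCCCCCCC/C=C\CCCCCCCCCCC[C@@H](OC(C)=C)C(C)=O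
F6 | step 6 | (R,Z)-1,1,1-trifluoro-5-(prop-1-en-2-yloxy)hexacos-17-ene-2,4-dione | CCCCCCCC/C=C\CCCCCCCCCCC[C@@H](OC(C)=C)C(=O)CC(=O)C(F)(F)F
F0 | step 4 | none | none
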